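**Retrosynthetic overview**

1. Ester C–O bond: target ⇐ himachal-2-ene-4α,7α-diol + O-acetylisovanillic acid (acylation, then release of the phenol).
2. Allylic alcohol ⇐ Wharton transposition of a 3α,4α-epoxy-2-ketone ⇐ 7-hydroxyhimachal-3-en-2-one; C-7 carbinol ⇐ axial CH3 addition to a C-7 ketone.
3. Ring B (seven-membered) ⇐ C8–C9 bond by intramolecular alkylation of a methyl ketone enolate; the methyl ketone comes from ozonolysis of the isopropenyl group.
4. C1–C11 quaternary–tertiary bond ⇐ visible-light decarboxylative tert-alkylation of the kinetic silyl dienol ether of (R)-carvone with 4-bromo-2,2-dimethylbutanoic acid.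
5. Ring order: ring A is bought as (R)-(−)-carvone, whose stereocentre becomes C-6 and controls C-1, C-4 and C-7; ring B is then closed onto it.

Assumption: 4-bromo-2,2-dimethylbutanoic acid and 3-acetoxy-4-methoxybenzoic acid are bought as catalogue compounds.

Numbering of the bicyclic compounds (himachalane): C-1 and C-6 are the ring-fusion carbons; C-2 to C-5 complete ring A (methyl on C-3); C-7 to C-11 complete ring B (C-7 next to C-6, gem-dimethyl C-11 next to C-1, methyl C-14 on C-7). H-1 is β, H-6 is α (trans fusion).

**Step 1**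
Reactants: 1 (R)-(−)-carvone
Product: 2 tert-butyl(dimethyl){[(3R)-6-methyl-3-(prop-1-en-2-yl)cyclohexa-1,5-dien-1-yl]oxy}silane
Conditions: LiN(iPr)2 (1.1 equiv), THF, −78 °C; TBSOTf (1.15 equiv), −78 → 0 °C
Reagents that add atoms: tert-butyldimethylsilyl trifluoromethanesulfonate, CC(C)(C)[Si](C)(C)OS(=O)(=O)C(F)(F)F
Why: Kinetic deprotonation of the enone at the α′ carbon (C-6 of carvone) and O-silylation of the cross-conjugated lithium dienolate give the 2-silyloxy-1,3-diene without touching the bought stereocentre (kinetic enolate formation, silyl enol ether synthesis).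

**Step 2**
Reactants: 2 silyl dienol ether (2 equiv); 3 4-bromo-2,2-dimethylbutanoic acid; 4 N-hydroxyphthalimide
Product: 6 (5R,6R)-6-(4-bromo-2-methylbutan-2-yl)-2-methyl-5-(prop-1-en-2-yl)cyclohex-2-en-1-one, via phthalimidyl ester 5 (not isolated)
Conditions: 3, 4, DIC (1.05 equiv), DMAP (5 mol %), CH2Cl2, 0 → 23 °C; then 2, fac-Ir(ppy)3 [fac-tris(2-phenylpyridinato)iridium] (1 mol %), degassed, 450 nm LEDs, 23 °C; then 1 M HCl, THF, 0 °C
Reagents that add atoms: none
Why: Proposed new method: a photoredox radical-polar crossover α′-tert-alkylation of a cross-conjugated silyl dienol ether, in which the excited iridium complex reduces ester 5, loss of CO2 gives the tertiary radical, the tetravalent iridium formed oxidises it (or its α-silyloxyallyl radical adduct) to the cation, the diene terminus C-6 is attacked anti to the neighbouring isopropenyl group and phthalimide anion removes the silyl group, so the C1–C11 bond and the trans (6R) centre, which is also the more stable epimer at this enolisable carbon, are set; the closest known reaction types are the photoredox decarboxylative alkylation of aryl silyl enol ethers with N-acyloxyphthalimides and the Lewis-acid SN1 tert-alkylation of silyl enol ethers.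

**Step 3**
Reactants: 6 bromo enone
Product: 8 (5R,6R)-5-acetyl-6-(4-bromo-2-methylbutan-2-yl)-2-methylcyclohex-2-en-1-one, via ozonide 7 (not isolated)
Conditions: O3, CH2Cl2, −78 °C (Sudan Red 7B end point); Me2S, −78 → 23 °C
Reagents that add atoms: ozone, [O-][O+]=O
Why: Ozone cleaves the electron-rich 1,1-disubstituted alkene much faster than the electron-poor enone double bond, and the neutral reductive work-up leaves both ring stereocentres untouched (Criegee ozonolysis).

**Step 4**
Reactants: 8 bromo diketone
Product: 9 (1R,6R)-14-norhimachal-3-ene-2,7-dione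
Conditions: LiN(iPr)2 (1.05 equiv), THF (0.01 M), −78 °C; DMPU (5 equiv), n-Bu4NI (10 mol %), −78 → 23 °C; aq. NH4Cl at 0 °C
Reagents that add atoms: none
Why: Kinetic deprotonation of the methyl ketone at CH3 is followed by a 7-(enolendo)-exo-tet C-alkylation on the primary bromide that closes ring B, helped by the gem-dimethyl group, while the five-membered enolendo Michael and aldol closures onto the enone are stereoelectronically disfavoured and the cold quench spares the two enolisable ring-fusion centres (intramolecular enolate alkylation).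

**Step 5**
Reactants: 9 bicyclic dione
Product: 10 (1R,6R,7R)-7-hydroxyhimachal-3-en-2-one
Conditions: MeAl(OAr)2 (Ar = 2,6-tBu2-4-MeC6H2; 3 equiv), toluene, −78 °C; CH3Li (1.5 equiv), −78 °C; 1 M HCl
Reagents that add atoms: methyllithium, [Li]C
Why: The bulky aluminium aryloxide binds the saturated C-7 ketone on its open equatorial (α) side, so CH3Li adds along the axial β path anti to H-6 and gives the 7β-methyl 7α-hydroxy (7R) carbinol, while the enone carbonyl, flanked by the tert-alkyl-bearing C-1 and the C-3 methyl group, is too crowded to react (Yamamoto amphiphilic alkylation).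

**Step 6**
Reactants: 10 hydroxy enone
Product: 11 (1R,3R,4R,6R,7R)-3,4-epoxy-7-hydroxyhimachalan-2-one
Conditions: 30% aq. H2O2 (4 equiv), NaOH (0.3 equiv), MeOH, 0 °C
Reagents that add atoms: hydrogen peroxide, OO
Why: Hydroperoxide adds axially to C-4 trans to the C-6 substituent, as with carvone and other 5-substituted cyclohexenones, so the epoxide lies on the α face and C-4 is fixed as R (Weitz–Scheffer nucleophilic epoxidation).

**Step 7**
Reactants: 11 epoxy ketone
Product: 13 (1R,4R,6R,7R)-himachal-2-ene-4,7-diol, via epoxy hydrazone 12 (not isolated)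
Conditions: N2H4·H2O (3 equiv), AcOH (0.2 equiv), MeOH, 0 → 23 °C
Reagents that add atoms: none
Why: The hydrazone of the α,β-epoxy ketone opens the epoxide and loses N2, giving the C2=C3 alkene and the C-4 alcohol with its C–O bond, and therefore its α configuration, unchanged (Wharton transposition).

**Step 8**
Reactants: 13 diol; 14 3-acetoxy-4-methoxybenzoic acid
Product: 16 (1R,4R,6R,7R)-7-hydroxyhimachal-2-en-4-yl 3-hydroxy-4-methoxybenzoate, via acetyl-protected ester 15 (not isolated)
Conditions: 14 (1.3 equiv), DIC (1.5 equiv), DMAP (0.3 equiv), CH2Cl2, 0 → 23 °C; then pyrrolidine (4 equiv), 23 °C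
Reagents that add atoms: none
Why: Steglich esterification acylates only the secondary allylic alcohol, with retention at C-4 and no reaction at the tertiary C-7 alcohol, and pyrrolidine then cleaves the phenolic acetate by aminolysis much faster than the alkyl benzoate.

**Compound list**

1 | (R)-(−)-carvone, (5R)-2-methyl-5-(prop-1-en-2-yl)cyclohex-2-en-1-one | CC1=CC[C@@H](C(C)=C)CC1=O | starting material
2 | tert-butyl(dimethyl){[(3R)-6-methyl-3-(prop-1-en-2-yl)cyclohexa-1,5-dien-1-yl]oxy}silane | CC1=CC[C@@H](C(C)=C)C=C1O[Si](C)(C)C(C)(C)C | intermediate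
3 | 4-bromo-2,2-dimethylbutanoic acid | CC(C)(CCBr)C(=O)O | starting material
4 | N-hydroxyphthalimide | O=C1c2ccccc2C(=O)N1O | starting material
5 | 1,3-dioxoisoindolin-2-yl 4-bromo-2,2-dimethylbutanoate | CC(C)(CCBr)C(=O)ON1C(=O)c2ccccc2C1=O | intermediate (not isolated)
6 | (5R,6R)-6-(4-bromo-2-methylbutan-2-yl)-2-methyl-5-(prop-1-en-2-yl)cyclohex-2-en-1-one (trans) | CC1=CC[C@@H](C(C)=C)[C@H](C(C)(C)CCBr)C1=O | intermediate
7 | (5R,6R)-6-(4-bromo-2-methylbutan-2-yl)-2-methyl-5-(3-methyl-1,2,4-trioxolan-3-yl)cyclohex-2-en-1-one (both epimers at the trioxolane carbon) | CC1=CC[C@@H](C2(C)OOCO2)[C@H](C(C)(C)CCBr)C1=O | intermediate (not isolated)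
8 | (5R,6R)-5-acetyl-6-(4-bromo-2-methylbutan-2-yl)-2-methylcyclohex-2-en-1-one | CC1=CC[C@@H](C(C)=O)[C@H](C(C)(C)CCBr)C1=O | intermediate
9 | (1R,6R)-14-norhimachal-3-ene-2,7-dione (trans-fused, H-1 β, H-6 α) | CC1=CC[C@H]2C(=O)CCCC(C)(C)[C@@H]2C1=O | intermediate
10 | (1R,6R,7R)-7-hydroxyhimachal-3-en-2-one (7α-OH, 7β-CH3) | CC1=CC[C@H]2[C@](C)(O)CCCC(C)(C)[C@@H]2C1=O | intermediate
11 | (1R,3R,4R,6R,7R)-3,4-epoxy-7-hydroxyhimachalan-2-one (3α,4α-epoxide) | C[C@@]12O[C@@H]1C[C@H]3[C@](C)(O)CCCC(C)(C)[C@@H]3C2=O | intermediate
12 | hydrazone of 11 at C-2 | C[C@@]12O[C@@H]1C[C@H]3[C@](C)(O)CCCC(C)(C)[C@@H]3C2=NN | intermediate (not isolated)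
13 | (1R,4R,6R,7R)-himachal-2-ene-4,7-diol (4α-OH, 7α-OH) | O[C@@H]1C[C@@H]2[C@@H](C=C1C)C(C)(C)CCC[C@@]2(C)O | intermediate
14 | 3-acetoxy-4-methoxybenzoic acid | COc1ccc(C(=O)O)cc1OC(C)=O | starting material
15 | (1R,4R,6R,7R)-7-hydroxyhimachal-2-en-4-yl 3-acetoxy-4-methoxybenzoate | COc1ccc(C(=O)O[C@@H]2C[C@@H]3[C@@H](C=C2C)C(C)(C)CCC[C@@]3(C)O)cc1OC(C)=O | intermediate (not isolated)
16 | (1R,4R,6R,7R)-7-hydroxyhimachal-2-en-4-yl 3-hydroxy-4-methoxybenzoate | COc1ccc(C(=O)O[C@@H]2C[C@@H]3[C@@H](C=C2C)C(C)(C)CCC[C@@]3(C)O)cc1O | target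

**Step count and risks**

Total steps: 8. Longest linear sequence: 8 (steps 1 to 8 from (R)-carvone; compounds 3, 4 and 14 are bought).

Steps most likely to fail:

Step 2 (the proposed photochemical alkylation). The tertiary radical may add at the other diene terminus, the cation may be lost by elimination, or conversion at the crowded C-6 may be low. The fallback is known chemistry, the Lewis-acid SN1 tert-alkylation of silyl enol ethers (Reetz alkylation): it sets out from 2, which is treated with commercial 1-bromo-3-chloro-3-methylbutane and TiCl4 in CH2Cl2 at −78 to −40 °C, and it comes back to the route at 6; it makes no new compound (F0).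

Step 4 (seven-membered ring closure by enolate alkylation). Enolate equilibration to the ring-fusion carbon would close a five-membered ring instead, and it could also epimerise C-6. The fallback replaces the ketone enolate by a metallated hydrazone, which forms only at the methyl group and does not equilibrate. It sets out from 8: condensation with 1,1-dimethylhydrazine at the unhindered methyl ketone gives the N,N-dimethylhydrazone F1; LiN(iPr)2 in THF metallates its methyl group and the aza-enolate closes ring B to the bicyclic hydrazone F2; hydrolysis with aqueous oxalic acid returns the route at 9.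

Step 5 (methyl addition at C-7). CH3Li may also attack the enone, 1,2 or 1,4, and the facial selectivity on the seven-membered ring may be lower than on cyclohexanones.

**Further compounds**

F0 | step 2 | none | none
F1 | step 4 | (5R,6R)-6-(4-bromo-2-methylbutan-2-yl)-5-[1-(2,2-dimethylhydrazinylidene)ethyl]-2-methylcyclohex-2-en-1-one | CC1=CC[C@@H](C(C)=NN(C)C)[C@H](C(C)(C)CCBr)C1=O
F2 | step 4 | (1R,6R)-14-norhimachal-3-ene-2,7-dione 7-(N,N-dimethylhydrazone) | CC1=CC[C@H]2C(=NN(C)C)CCCC(C)(C)[C@@H]2C1=O
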